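**Retrosynthetic overview**
1. The target is the all-cis (2R,3R,4S) 4',7-dihydroxyflavan-3-ol unit joined C4→C8 to (−)-epicatechin; the last step is hydrogenolysis of eight benzyl ethers.
2. The C4–H bond is made on the closed ring C by ionic hydrogenation of a C4 tertiary carbinol; hydride enters opposite the axial 3-benzyloxy group, which gives the 2,3-cis-3,4-cis triad.
3. The C4–C8 bond comes from 1,2-addition of C8-lithiated penta-O-benzyl-(−)-epicatechin (chiral pool, all its rings bought intact) to the C4 ketone of a 2,3-cis flavan-4-one.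
4. Ring C, the only ring formed, is closed at O1–C8a by intramolecular SNAr. C8a of ring A is ortho to C4a, so a ketone at C4 activates the C8a–F bond, and the C2 oxygen sits five atoms away (O–C2–C3–C4–C4a–C8a). The C2–O bond is never broken, so the syn diad survives as the otherwise inaccessible cis-flavanone; the carbonyl is then used and removed.
5. The open-chain precursor comes from an Evans syn-glycolate aldol (C2 and C3), Weinreb amide formation and addition of the 4-benzyloxy-2-fluorophenyl Grignard reagent (ring A).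

Key step: step 9

Remark: the carbinol configuration at C4 of compound 18 is drawn for the expected epimer (aryl trans to the 3-benzyloxy group); either epimer gives the same cation in step 10.

**Step 1**
Reactants: 1 (−)-epicatechin
Product: 2 5,7,3',4'-tetra-O-benzyl-(−)-epicatechin
Conditions: BnBr (4.2 equiv), K2CO3, DMF, 0 °C to rt
Reagents that add atoms: benzyl bromide, BrCc1ccccc1
Why: Williamson etherification in which carbonate deprotonates only the four phenols, so the aliphatic 3-hydroxyl stays free and no stereocenter is touched.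

**Step 2**
Reactants: 2 5,7,3',4'-tetra-O-benzyl-(−)-epicatechin
Product: 3 3,5,7,3',4'-penta-O-benzyl-(−)-epicatechin
Conditions: NaH, BnBr, DMF, 0 °C to rt
Reagents that add atoms: benzyl bromide, BrCc1ccccc1
Why: Williamson etherification of the secondary alkoxide; with all phenols capped the flavan cannot ring-open under base, so C2 and C3 keep their configuration.

**Step 3**
Reactants: 3 3,5,7,3',4'-penta-O-benzyl-(−)-epicatechin
Product: 4 8-bromo-3,5,7,3',4'-penta-O-benzyl-(−)-epicatechin
Conditions: NBS, CH2Cl2, −40 °C to rt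
Reagents that add atoms: N-bromosuccinimide, O=C1CCC(=O)N1Br
Why: Electrophilic aromatic bromination of the phloroglucinol-type ring, which for 5,7-dialkoxyflavans is known to take place at C8 in preference to C6.

**Step 4**
Reactants: 5 4-bromo-3-fluorophenol
Product: 6 4-(benzyloxy)-1-bromo-2-fluorobenzene
Conditions: BnBr, K2CO3, acetone, reflux
Reagents that add atoms: benzyl bromide, BrCc1ccccc1
Why: Williamson etherification of the phenol; the aryl halides are inert under these conditions.

**Step 5**
Reactants: 7 (S)-4-benzyloxazolidin-2-one; 8 (benzyloxy)acetyl chloride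
Product: 9 (S)-4-benzyl-3-[(benzyloxy)acetyl]oxazolidin-2-one
Conditions: Et3N, DMAP (cat.), CH2Cl2, 0 °C to rt
Reagents that add atoms: none
Why: Nucleophilic acyl substitution (DMAP-catalysed N-acylation of the oxazolidinone); the auxiliary stereocenter is not involved.

**Step 6**
Reactants: 9 (S)-4-benzyl-3-[(benzyloxy)acetyl]oxazolidin-2-one; 10 4-(benzyloxy)benzaldehyde
Product: 12 (S)-4-benzyl-3-[(2S,3R)-2-(benzyloxy)-3-[4-(benzyloxy)phenyl]-3-hydroxypropanoyl]oxazolidin-2-one, via Z-boron enolate 11 (not isolated)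
Conditions: Bu2BOTf, Et3N, CH2Cl2, −78 to 0 °C; then 10, −78 to 0 °C; pH 7 buffer, MeOH, H2O2, 0 °C
Reagents that add atoms: none
Why: Evans syn-aldol reaction of a glycolate imide, in which the Z-boron enolate reacts through a closed chair transition state on the enolate face remote from the auxiliary benzyl group, setting both new centers (2S,3R, syn) under auxiliary control.

**Step 7**
Reactants: 12 (S)-4-benzyl-3-[(2S,3R)-2-(benzyloxy)-3-[4-(benzyloxy)phenyl]-3-hydroxypropanoyl]oxazolidin-2-one
Product: 13 (2S,3R)-2-(benzyloxy)-3-[4-(benzyloxy)phenyl]-3-hydroxy-N-methoxy-N-methylpropanamide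
Conditions: MeNHOMe·HCl, AlMe3, CH2Cl2, −10 to 0 °C; then cold 0.5 M HCl
Reagents that add atoms: N,O-dimethylhydroxylamine hydrochloride, CNOC.Cl
Why: Aminolysis of the imide by the aluminium amide of N,O-dimethylhydroxylamine (Weinreb amide formation), directed to the exocyclic carbonyl by the aluminium alkoxide of the β-hydroxyl and leaving both stereocenters unchanged.

**Step 8**
Reactants: 13 (2S,3R)-2-(benzyloxy)-3-[4-(benzyloxy)phenyl]-3-hydroxy-N-methoxy-N-methylpropanamide; 6 4-(benzyloxy)-1-bromo-2-fluorobenzene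
Product: 15 (2S,3R)-2-(benzyloxy)-1-[4-(benzyloxy)-2-fluorophenyl]-3-[4-(benzyloxy)phenyl]-3-hydroxypropan-1-one, via aryl Grignard reagent 14 (not isolated)
Conditions: 6 (3 equiv), iPrMgCl·LiCl, THF, −15 °C; then 13, −20 to 0 °C; aq. NH4Cl
Reagents that add atoms: none
Why: Weinreb ketone synthesis in which bromine–magnesium exchange gives the ortho-fluoroaryl Grignard reagent, one equivalent deprotonates the hydroxyl and a second adds to the amide to give a chelated tetrahedral intermediate that can neither over-add nor enolise, so the stereodiad is kept.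

**Step 9**
Reactants: 15 (2S,3R)-2-(benzyloxy)-1-[4-(benzyloxy)-2-fluorophenyl]-3-[4-(benzyloxy)phenyl]-3-hydroxypropan-1-one; 4 8-bromo-3,5,7,3',4'-penta-O-benzyl-(−)-epicatechin
Product: 18 (2R,3S,4S)-3,7-bis(benzyloxy)-2-[4-(benzyloxy)phenyl]-4-[(2R,3R)-3,5,7-tris(benzyloxy)-2-[3,4-bis(benzyloxy)phenyl]chroman-8-yl]chroman-4-ol, via cis-flavan-4-one 16 (not isolated), via C8-aryllithium 17 (not isolated)
Conditions: KH (1.05 equiv), THF (high dilution), −40 to 0 °C; then cannulated at −78 °C into 17 [from 4, t-BuLi (2.6 equiv), THF, −78 °C]; aq. NH4Cl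
Reagents that add atoms: none
Why: KH converts the benzylic hydroxyl of 15 into its alkoxide, which adds to the fluorine-bearing carbon of ring A (C8a, ortho to the C4 carbonyl) to give a carbonyl-stabilised Meisenheimer adduct that loses fluoride: an intramolecular SNAr, 6-exo closure of ring C through the O1–C8a bond, the known route from β-hydroxy 2-fluoroaryl ketones to chroman-4-ones. No bond to C2 or C3 is broken, so the syn diad set in step 6 is carried unchanged into the 2,3-cis flavan-4-one 16, the thermodynamically disfavoured isomer that the usual oxa-Michael closure (which equilibrates C2 and C3) does not deliver. The step needs ring closure to outrun retro-aldol cleavage of the alkoxide and deprotonation at C3: the ortho-acyl activation, the six-membered transition state, high dilution and low temperature favour closure, one equivalent of a base that leaves no proton source is used, and the 3-oxygen is blocked as a benzyl ether so that no five-membered closure competes. The labile ketone 16 is not isolated but added at −78 °C to aryllithium 17 (bromine–lithium exchange at C8 of the epicatechin unit), whose 1,2-addition to the C4 carbonyl, a known reaction of protected flavan-4-ones, forges the C4–C8 interflavan bond, so that every ring and every skeletal bond of the target is in place after this operation. The new carbinol center is expected to arise from attack opposite the axial 3-benzyloxy group, but it is not controlled on purpose because step 10 ionises it.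

**Step 10**
Reactants: 18 (2R,3S,4S)-3,7-bis(benzyloxy)-2-[4-(benzyloxy)phenyl]-4-[(2R,3R)-3,5,7-tris(benzyloxy)-2-[3,4-bis(benzyloxy)phenyl]chroman-8-yl]chroman-4-ol
Product: 19 (2R,3R,4S)-3,7-bis(benzyloxy)-2-[4-(benzyloxy)phenyl]-4-[(2R,3R)-3,5,7-tris(benzyloxy)-2-[3,4-bis(benzyloxy)phenyl]chroman-8-yl]chroman
Conditions: Bu3SnH, CF3CO2H, CH2Cl2, 0 °C
Reagents that add atoms: none
Why: Ionic hydrogenation in which acid ionises the tertiary, doubly benzylic carbinol to a C4 cation stabilised by the para-benzyloxy group of ring A and by the trialkoxyaryl ring, and the tin hydride attacks the face opposite the axial 3-benzyloxy group, so the C8 aryl ends cis to the 3-oxygen and to the 2-aryl group (new center C4 = S), a known way to 3,4-cis 4-arylflavans.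

**Step 11**
Reactants: 19 (2R,3R,4S)-3,7-bis(benzyloxy)-2-[4-(benzyloxy)phenyl]-4-[(2R,3R)-3,5,7-tris(benzyloxy)-2-[3,4-bis(benzyloxy)phenyl]chroman-8-yl]chroman
Product: 20 (2R,3R,4S)-2-(4-hydroxyphenyl)-4-[(2R,3R)-2-(3,4-dihydroxyphenyl)-3,5,7-trihydroxychroman-8-yl]chroman-3,7-diol
Conditions: H2 (1 atm), Pd(OH)2/C, THF/MeOH, rt
Reagents that add atoms: none
Why: Hydrogenolysis of the eight benzyl ethers over Pd(OH)2 on carbon, under which the ring C–O bonds and the interflavan C–C bond of flavan-3-ols are known to survive, so all five stereocenters are retained.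

**Compound list**
1 | (−)-epicatechin, (2R,3R)-2-(3,4-dihydroxyphenyl)chroman-3,5,7-triol | Oc1cc(O)c2c(c1)O[C@H](c1ccc(O)c(O)c1)[C@H](O)C2 | starting material
2 | 5,7,3',4'-tetra-O-benzyl-(−)-epicatechin | c5ccccc5COc1cc(OCc5ccccc5)c2c(c1)O[C@H](c1ccc(OCc5ccccc5)c(OCc5ccccc5)c1)[C@H](O)C2 | intermediate
3 | 3,5,7,3',4'-penta-O-benzyl-(−)-epicatechin | c5ccccc5COc1cc(OCc5ccccc5)c2c(c1)O[C@H](c1ccc(OCc5ccccc5)c(OCc5ccccc5)c1)[C@H](OCc5ccccc5)C2 | intermediate
4 | 8-bromo-3,5,7,3',4'-penta-O-benzyl-(−)-epicatechin | c5ccccc5COc1cc(OCc5ccccc5)c2c(c1Br)O[C@H](c1ccc(OCc5ccccc5)c(OCc5ccccc5)c1)[C@H](OCc5ccccc5)C2 | intermediate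
5 | 4-bromo-3-fluorophenol | Oc1ccc(Br)c(F)c1 | starting material
6 | 4-(benzyloxy)-1-bromo-2-fluorobenzene | Fc1cc(OCc2ccccc2)ccc1Br | intermediate
7 | (S)-4-benzyloxazolidin-2-one | O=C1N[C@@H](Cc2ccccc2)CO1 | starting material
8 | (benzyloxy)acetyl chloride | ClC(=O)COCc1ccccc1 | starting material
9 | (S)-4-benzyl-3-[(benzyloxy)acetyl]oxazolidin-2-one | O=C(COCc1ccccc1)N1C(=O)OC[C@@H]1Cc1ccccc1 | intermediate
10 | 4-(benzyloxy)benzaldehyde | O=Cc1ccc(OCc2ccccc2)cc1 | starting material
11 | (Z)-dibutylboron enolate of 9 | CCCCB(CCCC)O/C(=C\OCc1ccccc1)N1C(=O)OC[C@@H]1Cc1ccccc1 | intermediate (not isolated)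
12 | (S)-4-benzyl-3-[(2S,3R)-2-(benzyloxy)-3-[4-(benzyloxy)phenyl]-3-hydroxypropanoyl]oxazolidin-2-one | c5ccccc5COc1ccc([C@@H](O)[C@H](OCc5ccccc5)C(=O)N2C(=O)OC[C@@H]2Cc3ccccc3)cc1 | intermediate
13 | (2S,3R)-2-(benzyloxy)-3-[4-(benzyloxy)phenyl]-3-hydroxy-N-methoxy-N-methylpropanamide | c5ccccc5COc1ccc([C@@H](O)[C@H](OCc5ccccc5)C(=O)N(C)OC)cc1 | intermediate
14 | [4-(benzyloxy)-2-fluorophenyl]magnesium chloride (LiCl complex in solution) | Fc1cc(OCc2ccccc2)ccc1[Mg]Cl | intermediate (not isolated)
15 | (2S,3R)-2-(benzyloxy)-1-[4-(benzyloxy)-2-fluorophenyl]-3-[4-(benzyloxy)phenyl]-3-hydroxypropan-1-one | c5ccccc5COc1ccc([C@@H](O)[C@H](OCc5ccccc5)C(=O)c2ccc(OCc5ccccc5)cc2F)cc1 | intermediate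
16 | (2R,3S)-3,7-bis(benzyloxy)-2-[4-(benzyloxy)phenyl]chroman-4-one (2,3-cis) | c5ccccc5COc1ccc([C@H]2Oc3cc(OCc5ccccc5)ccc3C(=O)[C@H]2OCc5ccccc5)cc1 | intermediate (not isolated)
17 | [(2R,3R)-3,5,7-tris(benzyloxy)-2-[3,4-bis(benzyloxy)phenyl]chroman-8-yl]lithium | c5ccccc5COc1cc(OCc5ccccc5)c2c(c1[Li])O[C@H](c1ccc(OCc5ccccc5)c(OCc5ccccc5)c1)[C@H](OCc5ccccc5)C2 | intermediate (not isolated)
18 | (2R,3S,4S)-3,7-bis(benzyloxy)-2-[4-(benzyloxy)phenyl]-4-[(2R,3R)-3,5,7-tris(benzyloxy)-2-[3,4-bis(benzyloxy)phenyl]chroman-8-yl]chroman-4-ol | c5ccccc5COc1ccc([C@H]2Oc3cc(OCc5ccccc5)ccc3[C@@](c3c(OCc5ccccc5)cc(OCc5ccccc5)c4c3O[C@H](c3ccc(OCc5ccccc5)c(OCc5ccccc5)c3)[C@H](OCc5ccccc5)C4)(O)[C@H]2OCc5ccccc5)cc1 | intermediate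
19 | (2R,3R,4S)-3,7-bis(benzyloxy)-2-[4-(benzyloxy)phenyl]-4-[(2R,3R)-3,5,7-tris(benzyloxy)-2-[3,4-bis(benzyloxy)phenyl]chroman-8-yl]chroman (octa-O-benzyl target) | c5ccccc5COc1ccc([C@H]2Oc3cc(OCc5ccccc5)ccc3[C@@H](c3c(OCc5ccccc5)cc(OCc5ccccc5)c4c3O[C@H](c3ccc(OCc5ccccc5)c(OCc5ccccc5)c3)[C@H](OCc5ccccc5)C4)[C@H]2OCc5ccccc5)cc1 | intermediate
20 | (2R,3R,4S)-2-(4-hydroxyphenyl)-4-[(2R,3R)-2-(3,4-dihydroxyphenyl)-3,5,7-trihydroxychroman-8-yl]chroman-3,7-diol | Oc1ccc([C@H]2Oc3cc(O)ccc3[C@@H](c3c(O)cc(O)c4c3O[C@H](c3ccc(O)c(O)c3)[C@H](O)C4)[C@H]2O)cc1 | target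

**Step count and risks**
Total step count: 11. Longest linear sequence: 7 steps (steps 5 to 11, from 7 and 8).

Steps most likely to fail:

Step 9. The alkoxide of 15 may fragment by retro-aldol reaction faster than it closes, the cis-flavanone may epimerise at C3 by proton transfer before it is trapped, and the aryllithium may enolise the ketone instead of adding. The fallback sets out from 15 and moves the same O1–C8a closure to the alcohol oxidation level. NaBH4 in MeOH at 0 °C should reduce the ketone to the 1,3-diol F1 (both C1 epimers serve). Lithium 2,2,6,6-tetramethylpiperidide in THF (−78 to 0 °C) should then form the dialkoxide, lithiate the ring position between fluorine and the benzyloxy group and eliminate lithium fluoride to give the 3-alkoxyaryne. The C3 alkoxide adds to the aryne carbon meta to the benzyloxy group (the distal carbon, also the only one that gives a six-membered ring), giving the flavan-4-ol F2. Dess–Martin periodinane with NaHCO3 in CH2Cl2 should then give the ketone under neutral conditions. The fallback comes back to the route at 16, which is added to 17 as in the second half of step 9.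

Step 10. Hydride may be delivered to the wrong face of the cation, or the cation may lose the C3 proton instead of being reduced. The fallback sets out from 18. Dehydration with camphorsulfonic acid in toluene should give the 3-benzyloxy-4-aryl-2H-chromene F3, in which C2 is the only stereocenter left in ring C. Hydrogenation over PtO2 in EtOAc, with the benzyl ethers retained, should add both hydrogens to the face opposite the C2 aryl group and so place the 3-oxygen and the 4-aryl group cis to it. The fallback comes back to the route at 19.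

Step 8. The ortho-fluoroaryl Grignard reagent may decompose to an aryne before it adds, and the magnesium alkoxide of 13 may undergo retro-aldol cleavage during the slow addition. The fallback sets out from 12 and replaces the carbanion addition by a neutral acyl cross-coupling. Lithium ethanethiolate in THF at 0 °C should cleave the auxiliary to the S-ethyl thioester F4. Transmetalation of 14 with ZnCl2 at −15 °C should give the arylzinc chloride F5, which should couple with F4 under PdCl2(PPh3)2 catalysis in THF/toluene at rt (Fukuyama coupling) in the presence of the free hydroxyl. The fallback comes back to the route at 15.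

**Further compounds**
F1 | step 9 | (2S,3R)-2-(benzyloxy)-1-[4-(benzyloxy)-2-fluorophenyl]-3-[4-(benzyloxy)phenyl]propane-1,3-diol (both C1 epimers) | c5ccccc5COc1ccc([C@@H](O)[C@H](OCc5ccccc5)C(O)c2ccc(OCc5ccccc5)cc2F)cc1
F2 | step 9 | (2R,3R)-3,7-bis(benzyloxy)-2-[4-(benzyloxy)phenyl]chroman-4-ol (both C4 epimers) | c5ccccc5COc1ccc([C@H]2Oc3cc(OCc5ccccc5)ccc3C(O)[C@H]2OCc5ccccc5)cc1
F3 | step 10 | (2R)-3,7-bis(benzyloxy)-2-[4-(benzyloxy)phenyl]-4-[(2R,3R)-3,5,7-tris(benzyloxy)-2-[3,4-bis(benzyloxy)phenyl]chroman-8-yl]-2H-chromene | c5ccccc5COc1ccc([C@H]2Oc3cc(OCc5ccccc5)ccc3C(c3c(OCc5ccccc5)cc(OCc5ccccc5)c4c3O[C@H](c3ccc(OCc5ccccc5)c(OCc5ccccc5)c3)[C@H](OCc5ccccc5)C4)=C2OCc5ccccc5)cc1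
F4 | step 8 | S-ethyl (2S,3R)-2-(benzyloxy)-3-[4-(benzyloxy)phenyl]-3-hydroxypropanethioate | c5ccccc5COc1ccc([C@@H](O)[C@H](OCc5ccccc5)C(=O)SCC)cc1
F5 | step 8 | [4-(benzyloxy)-2-fluorophenyl]zinc chloride | Fc1cc(OCc2ccccc2)ccc1[Zn]Cl
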